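## The problem

The target 29 joins two ring systems through a single bond, C8–C14; the atoms are numbered C1–C10 for the hydroazulene (cycloheptane C1–C5/C9/C10 with the gem-dimethyl group on C4 and the methylene on C10; cyclopentane C5–C9 with quaternary C8), C14 for the carbon on C8, then C13, C12 (acetoxy carbon), C11 (lactone carbonyl), C15 (acetal carbon) and C16 (carbon bearing CO2Me). The carbocycle is a cis-fused hydroazulene with three contiguous stereocentres: H5 and H9 are cis, the C8 methyl lies on the face of C10, and C14 lies on the face of the ring-fusion hydrogens. The heterocycle is a 2,7-dioxabicyclo[3.2.1]octan-3-one (tetrahydrofuran O–C15–C14–C13–C16 bridged by the δ-lactone C15–O–C11–C12–C13) with five stereocentres. Of these only C13 is configurationally inert: C15 is an acetal carbon, C14 is α to it, and C16 and C12 are α to carbonyl groups. The target is the isomer in which each of the three clefts between the bridges holds one substituent and one hydrogen (hydroazulene syn to the lactone bridge, ester exo, acetate on the side of the tetrahydrofuran bridge). Because the link joins a quaternary to a tertiary carbon, every bond made at C14 is a neopentyl one and the carbocycle can pass little stereochemical information to C13, which therefore needs its own control element. The fragile groups are the acyloxy acetal and the α-acetoxy lactone (base, nucleophiles), the 1,1-disubstituted alkene (acid, peracid, radicals) and H9 once C10 is a carbonyl. The feature that opens the key step is the substitution of C8: a methyl group, the one-carbon link C14 and the neighbouring ring-fusion carbon C9 are what remains when C9 migrates from a carbinol carbon (the later C14) to the methyl-bearing epoxide carbon of a fused cyclohexane, and that cyclohexane, with its cis fusion, gem-dimethyl group and C10 oxygen, is a Diels–Alder adduct of a cycloheptenone.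

## Retrosynthesis

**Methylene last.** The C10=CH2 bond of 29 is cut to ketone 28, which comes from dioxolane 27. The alkene would not survive the peracid, Lewis acid, radical and strong-acid steps that precede it, and a free C10 ketone would interfere with enolate chemistry at C12. The forward reaction must methylenate a hindered, epimerizable ketone without touching an acetate, an ester and an acyloxy acetal.

**C12–O bond.** Acetate 27 is traced through alcohol 26 to lactone 25, in which C12 is a methylene group. Bringing this oxygen in with an acyclic side chain would leave C12 uncontrolled. In the bicycle one face of the lactone enolate is covered by the hydroazulene on C14. The forward step must enolize the lactone rather than the α-alkoxy ester.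

**Lactone O–C15 bond.** Cutting the acyloxy acetal of 25 gives the 2-methoxytetrahydrofuran 23 carrying a tert-butyl acetate arm on C13 (free acid 24 in the flask). This removes C15 and C14 as stereochemical problems: the acid reaches the oxocarbenium carbon only from its own face, and C14 can equilibrate through the enol ether. Only C13 and C16 have to be correct in 23.

**C14–C13 bond.** 23 is opened at C14–C13 to bromoacetal 22, which is assembled from enol ether 16 and hydroxy diester 21 by forming C15–O and C14–Br. A radical is chosen because C14 is neopentyl. This bond is preferred to a two-bond photocycloaddition (C14–C15 and C12–C13) because the 5-exo closure onto C13 puts the new side chain trans to the C16 ester, which is the relationship of the target. The heterocycle is thereby reduced to a five-carbon chiral building block.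

**Building block.** 21 is traced through acid 20, diol 19 and enoate 18 to the glyceraldehyde acetonide 17, which supplies C16 in the (R) configuration of the target once its formyl group has become the alkene arm.

**C15 and the C7 oxygen.** Enol ether 16 comes from aldehyde 15 by one-carbon olefination. 15 is the key-step product 9 without its C7 oxygen. That oxygen is removed through alcohol 14, cyclic thionocarbonate 12 and diol 11. The detour through the reduced C14 oxidation level is deliberate for two reasons:
- A C7 radical next to a formyl- or vinyl-bearing C8 would undergo a 1,2-shift.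
- A free or silylated C7 oxygen cis to C14 would later trap the C15 oxocarbenium ion.

**Key disconnection.** Aldehyde 9 is traced to epoxy silyl ether 8: the C8–C9 bond is cut and C9 is reconnected to C14. This converts the quaternary centre of a cyclopentane into a trisubstituted epoxide of a cyclohexane, whose configuration is set by a face-selective epoxidation. The forward step must make C9, not hydride, migrate.

**Cyclohexene.** 8 comes from alkene 7 and this from ketone 6, the adduct of enone 3 and diene 5 (bonds C9–C14 and C5–C6). One cycloaddition gives the cis fusion, the gem-dimethyl group, the C10 oxygen and the anti relationship needed later between the silyloxy group and the epoxide. It must be endo-selective and enantioselective on a dienophile whose β-carbon is neopentyl.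

**Starting materials.** 3 is the one-carbon ring expansion product of 1; 5 is the silyl dienol ether of 4.

## Roads not taken

**Alternative 1:** The cut is made in the seven-membered ring (C10–C1 and C4–C5), which is assembled on a cyclopentene that already carries C8. The rhodium carbenoid from the cyclopentenyl diazoacetate A1 cyclopropanates the terminal alkene of 4-methylpenta-1,3-diene A2, and the cis-divinylcyclopropane rearranges (Cope) to the bicyclo[5.3.0]decadiene ester A3.
- Merits: it is convergent, it builds the whole cycloheptane with the gem-dimethyl carbon in one operation, there is no C7 oxygen to remove, and the ester on C10 is the future methylene carbon.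
- Weak points: the Cope step must bond to the fully substituted diene terminus C4, which forces a methyl group into the inside position of the boat transition state. C5 is set relative to a remote quaternary C8 whose two ring neighbours differ little. C9 is still sp2 in A3, so the cis fusion has to be made later at a tetrasubstituted alkene. C8 must be made enantioselectively beforehand. The two-carbon arm carries only C14 and C13, so the oxabicycle still lies ahead.
- Comparison: A3 would probably be reached in fewer steps than aldehyde 15, and that is a real advantage. The chosen plan sets against it that C5, C9 and C8 are all fixed by two stereospecific events (suprafacial cycloaddition and anti 1,2-shift) behind one enantio-determining step.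

**Alternative 2:** The cut is made in the heterocycle only (C14–C15 and C12–C13). Triplet-sensitized irradiation of the β-alkoxyacrylate A4 gives the 2-oxabicyclo[2.1.1]hexane diester A5, and acid then opens the donor–acceptor cyclobutane bond C15–C12 and closes the lactone.
- Merits: it is the shortest way to the oxabicycle. It makes both bonds at the neopentyl C14 in one step, needs no tin, and would save about four steps over the bromoacetal/radical sequence and its building block.
- Weak points: the first bond is expected to form 5-exo from C12 to C13, and the usual preference puts the C16 ester trans to the new exocyclic bond, which is the opposite of what the target needs. A wrong C13 cannot be repaired later. The exocyclic methylene of A4 would have to survive sensitization and the acid used for lactonization. The alternative is also silent on how the hydroazulene is made.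
- Comparison: if the facial selectivity turned out favourable it would be the better endgame. The chosen plan sets against it a C16→C13 relay that runs in the normal sense and a C14 centre that corrects itself in acid.

**Alternative 3:** The cut follows the presumed biogenesis (C5–C9 formed, C5–C10 broken). Buffered solvolysis of the equatorial C9 mesylate A6 of a trans-decalin shifts C5 from C10 to C9 and the C10 cation loses a methyl proton to give the hydroazulene A7.
- Merits: one step sets the ring sizes, the cis fusion and the exocyclic alkene, with no C10 protecting group and no late methylenation. In this respect it is better than the chosen plan.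
- Weak points: the leaving group sits on a secondary carbon between two quaternary centres. Two ring bonds are antiperiplanar to an equatorial C9 leaving group (C10–C5 and C8–C7), so contraction toward C8 competes. The C10 cation can also lose a ring proton to give the more substituted endocyclic alkene. A decalin with a quaternary C8 carrying a two-carbon arm is not a chiral-pool pattern and must itself be synthesized. The arm again supplies only C14 and C13.
- Comparison: the chosen plan is longer in the carbocycle, but its 1,2-shift has a single bond able to migrate anti to the leaving group and the migration terminus is fixed by an epoxide.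

Key step: step 6

Assumption: the (S)-configured oxazaborolidinium catalyst is taken to deliver diene 5 to the face of enone 3 that gives the (1R,4aR,9aR) adduct 6; if the sense of induction is the reverse for this seven-membered enone, the (R)-catalyst is used and nothing else changes.

## Route

Step 1
Reactants: 1 4,4-dimethylcyclohex-2-en-1-one
Product: 3 4,4-dimethylcyclohept-2-en-1-one, via 4,4-dimethyl-7-(trimethylsilyl)cyclohept-2-en-1-one 2 (not isolated)
Conditions: Me3SiCHN2, AlMe3, CH2Cl2, −78 → −20 °C; then 1 M HCl, THF, rt
Reagents that add atoms: trimethylsilyldiazomethane, C[Si](C)(C)C=[N+]=[N-]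
Why: Lewis-acid-promoted diazoalkane ring expansion (Tiffeneau–Demjanov type): the diazo carbon adds to the activated carbonyl and the saturated CH2, not the vinyl carbon, migrates with loss of N2, so the new carbon enters on the saturated side. The neopentyl β-carbon disfavours dipolar addition to the C=C bond, and the α-silyl ketone is protodesilylated on acidic work-up.

Step 2
Reactants: 4 (E)-2-methylbut-2-enal
Product: 5 (1E)-2-methyl-1-(triethylsilyloxy)buta-1,3-diene
Conditions: Et3SiOSO2CF3, Et3N, Et2O, 0 °C
Reagents that add atoms: triethylsilyl trifluoromethanesulfonate, CC[Si](CC)(CC)OS(=O)(=O)C(F)(F)F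
Why: Soft enolization: O-silylation of the enal and γ-deprotonation by the amine give the silyl dienol ether, and the s-trans enal leads to the (1E) geometry needed for an endo cycloaddition.

Step 3
Reactants: 3 4,4-dimethylcyclohept-2-en-1-one; 5 (1E)-2-methyl-1-(triethylsilyloxy)buta-1,3-diene
Product: 6 cis-fused adduct (1R,4aR,9aR)-2,5,5-trimethyl-1-(triethylsilyloxy)-1,4,4a,5,6,7,8,9a-octahydro-9H-benzo[7]annulen-9-one
Conditions: (S)-B-(o-tolyl)oxazaborolidine from (S)-α,α-diphenylprolinol (20 mol%), HN(SO2CF3)2 (18 mol%), CH2Cl2, −40 → −20 °C
Reagents that add atoms: none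
Why: Catalytic enantioselective Diels–Alder reaction of a cyclic enone activated by a chiral oxazaborolidinium ion: the unsubstituted diene terminus bonds to the neopentyl β-carbon C5 and the silyloxy terminus to C9 (ortho orientation). Suprafacial addition to the cis enone fixes the cis ring fusion, the endo transition state puts the silyloxy group cis to C10, and the catalyst sets C5, C9 and C14 in one event.

Step 4
Reactants: 6 cis-fused adduct
Product: 7 C10 ethylene ketal of 6 (spiro-1,3-dioxolane; stereocentres unchanged)
Conditions: Me3SiOCH2CH2OSiMe3, Me3SiOSO2CF3 (5 mol%), CH2Cl2, −78 → −30 °C; pyridine quench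
Reagents that add atoms: 1,2-bis(trimethylsilyloxy)ethane, C[Si](C)(C)OCCO[Si](C)(C)C
Why: Aprotic ketalization with the bis-silyl glycol at low temperature; with no protic acid or base present the β-silyloxy ketone should neither eliminate nor epimerize at C9, and the SiEt3 ether is kept.

Step 5
Reactants: 7 C10 ethylene ketal
Product: 8 epoxy silyl ether (7,8-epoxide on the face of H5/H9/H14; OSiEt3 on the other face)
Conditions: mCPBA, NaHCO3, CH2Cl2, 0 °C
Reagents that add atoms: 3-chloroperbenzoic acid, OOC(=O)c1cccc(Cl)c1
Why: Prilezhaev epoxidation of the only alkene: the lower face of the cyclohexene carries the allylic OSiEt3 group and both seven-membered-ring bonds (C9–C10 with the dioxolane, C5–C4 with the methyl groups), so the peracid should add to the convex face of the ring-fusion hydrogens, anti to the silyloxy group.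

Step 6
Reactants: 8 epoxy silyl ether
Product: 9 hydroazulene aldehyde (8-CHO and 7-OSiEt3 on the face of H5/H9; 8-CH3 on the C10 face; C10 dioxolane)
Conditions: MeAl(OAr)2 [methylaluminium bis(4-bromo-2,6-di-tert-butylphenoxide), 2 equiv], CH2Cl2, −78 → −40 °C; then H2O
Reagents that add atoms: none
Why: Semipinacol rearrangement of a 2,3-epoxy silyl ether; the closest known type is the Lewis-acid ring contraction of cyclic anti-2,3-epoxy alcohol derivatives to 2-oxycyclopentanecarbaldehydes. The bulky aluminium Lewis acid binds the epoxide oxygen and lengthens the C8–O bond at the tertiary carbon. As charge builds at C8, the ring bond C14–C9 shifts to C8 from the face opposite the departing oxygen, with inversion at C8 and retention at C9, while the silyloxy oxygen stabilizes the charge developing at C14. The cyclopentane C5–C9 is thus closed by a 1,2-alkyl shift (ring contraction), not by an end-to-end cyclization; C14 leaves the ring as a silyl-oxocarbenium ion and the silyl group passes to the cis aluminium alkoxide on C7 through a six-membered array. The one new stereocentre, quaternary C8, is fixed by the epoxide configuration: oxygen on the face of H5/H9 makes C9 enter from the C10 face, so the methyl ends cis to C10 and the formyl group on the face of the ring-fusion hydrogens, and C7 keeps its C–O bond. The step needs C9 to migrate in preference to hydride: in the anti epoxy silyl ether H14 is syn to the epoxide oxygen and cannot reach the rear of C8, whereas the ring bond can. The low temperature and the hindered aprotic Lewis acid are chosen to spare the dioxolane.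

Step 7
Reactants: 9 hydroazulene aldehyde
Product: 11 diol (8-CH2OH and 7-OH cis on the face of H5/H9), via primary alcohol silyl ether 10 (not isolated)
Conditions: NaBH4, MeOH–THF, 0 °C; then AcOH, Bu4NF, THF, rt
Reagents that add atoms: none
Why: Hydride reduction removes the carbonyl first, so that fluoride desilylation cannot trigger retro-aldol cleavage of a β-hydroxy aldehyde; no stereocentre is touched.

Step 8
Reactants: 11 diol
Product: 12 six-membered cyclic thionocarbonate of 11
Conditions: 1,1'-thiocarbonyldiimidazole, DMAP (cat.), toluene, 80 °C
Reagents that add atoms: 1,1'-thiocarbonyldiimidazole, S=C(n1ccnc1)n1ccnc1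
Why: Thiocarbonylation of a cis-1,3-diol: the neopentyl primary and the secondary hydroxyl sit on the same face of the cyclopentane and close the cyclic thionocarbonate.

Step 9
Reactants: 12 cyclic thionocarbonate
Product: 14 7-deoxy primary alcohol (8-CH2OH; C7 is CH2), via S-stannyl thiocarbonate 13 (not isolated)
Conditions: Bu3SnH, AIBN (cat.), toluene, 110 °C; then NaOH, MeOH–H2O
Reagents that add atoms: none
Why: Barton–McCombie deoxygenation of a cyclic thionocarbonate: the stannyl radical adds to sulfur and the adduct fragments toward the secondary C7 radical rather than the primary neopentyl C14 radical. At this stage C8 carries only sp3 carbons, so the C7 radical has no 1,2-formyl or vinyl shift open to it; alkaline work-up frees the C14 alcohol.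

Step 10
Reactants: 14 7-deoxy primary alcohol
Product: 15 hydroazulene aldehyde without C7 oxygen
Conditions: Pr4N[RuO4] (5 mol%), N-methylmorpholine N-oxide, 4 Å sieves, CH2Cl2, rt
Reagents that add atoms: none
Why: Perruthenate-catalysed oxidation of a neopentyl primary alcohol; the aldehyde has no α-hydrogen and cannot epimerize.

Step 11
Reactants: 15 hydroazulene aldehyde
Product: 16 methyl enol ether (8-CH=CH-OMe; E/Z mixture)
Conditions: Ph3P(CH2OMe)Cl, KN(SiMe3)2, THF, 0 °C → rt
Reagents that add atoms: (methoxymethyl)triphenylphosphonium chloride, COC[P+](c1ccccc1)(c1ccccc1)c1ccccc1.[Cl-]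
Why: Wittig reaction with the non-stabilized methoxymethylene ylide, which adds even to α-quaternary aldehydes; the alkene geometry is irrelevant because both alkene carbons become sp3 in step 16.

Step 12
Reactants: 17 (S)-2,2-dimethyl-1,3-dioxolane-4-carbaldehyde
Product: 18 tert-butyl (2E)-3-[(4R)-2,2-dimethyl-1,3-dioxolan-4-yl]prop-2-enoate
Conditions: (EtO)2P(O)CH2CO2tBu, LiCl, DBU, MeCN, 0 °C → rt
Reagents that add atoms: tert-butyl 2-(diethoxyphosphoryl)acetate, CCOP(=O)(OCC)CC(=O)OC(C)(C)C
Why: Horner–Wadsworth–Emmons olefination under mild LiCl/amine conditions should give the (E)-enoate without epimerizing the α-alkoxy aldehyde; the descriptor changes from S to R only because the priorities change.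

Step 13
Reactants: 18 enoate acetonide
Product: 19 tert-butyl (2E,4R)-4,5-dihydroxypent-2-enoate
Conditions: AcOH/H2O (4:1), 40 °C
Reagents that add atoms: none
Why: Acid-catalysed acetonide hydrolysis; aqueous acetic acid leaves the tert-butyl ester intact.

Step 14
Reactants: 19 diol
Product: 20 (2R,3E)-5-tert-butoxy-2-hydroxy-5-oxopent-3-enoic acid
Conditions: TEMPO (cat.), NaOCl (cat.), NaClO2, phosphate buffer pH 6.7, MeCN, 35 °C
Reagents that add atoms: sodium chlorite, [Na+].[O-]Cl=O
Why: Oxoammonium oxidation is selective for the primary over the secondary allylic alcohol, and chlorite carries the aldehyde on to the acid at near-neutral pH, where the doubly activated C16–H should not enolize.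

Step 15
Reactants: 20 hydroxy acid
Product: 21 1-tert-butyl 5-methyl (2E,4R)-4-hydroxypent-2-enedioate
Conditions: Me3SiCHN2, MeOH/toluene, 0 °C
Reagents that add atoms: trimethylsilyldiazomethane, C[Si](C)(C)C=[N+]=[N-]
Why: Methyl ester formation by diazomethane generated from the silyl reagent and methanol; the neutral conditions keep the C16 configuration and the (E)-alkene.

Step 16
Reactants: 16 methyl enol ether; 21 hydroxy diester (3 equiv, excess recovered)
Product: 22 mixed bromoacetal (Br on C14; C15 carries OMe and the oxygen of 21; mixture at C14 and C15)
Conditions: NBS, CH2Cl2, −78 → −20 °C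
Reagents that add atoms: N-bromosuccinimide, O=C1CCC(=O)N1Br
Why: Bromoetherification of the enol ether: Br+ adds to C14 and the oxocarbenium ion at C15 is captured by the hydroxyl of 21, whose electron-poor alkene is inert to NBS. The configurations at C14 and C15 are not controlled and need not be.

Step 17
Reactants: 22 mixed bromoacetal
Product: 23 2-methoxytetrahydrofuran (16R-CO2Me; 13-CH2CO2tBu trans to it; mixture at C14 and C15)
Conditions: Bu3SnH, AIBN (cat.), benzene (0.01 M), 80 °C, slow addition
Reagents that add atoms: none
Why: Ueno–Stork radical cyclization: the C14 radical adds 5-exo-trig to the enoate β-carbon C13, a bond that a polar reaction could hardly make at this neopentyl position, and the α-ester radical is reduced. In the chair-like transition state the C16 ester is pseudo-equatorial, which places the new side chain on C13 trans to it, as in the target.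

Step 18
Reactants: 23 2-methoxytetrahydrofuran
Product: 25 bicyclic lactone 2,7-dioxabicyclo[3.2.1]octan-3-one (C12 is CH2; C10 dioxolane; other centres as in 29), via carboxylic acid acetal 24 (not isolated)
Conditions: CF3CO2H/CH2Cl2 (1:4, anhydrous), 0 °C → rt; evaporation with toluene
Reagents that add atoms: none
Why: Acidolysis of the tert-butyl ester and ionization of the methyl acetal to the cyclic oxocarbenium ion, which the C11 acid can reach only from the face of its own arm on C13, closing the six-membered lactone as an acyloxy acetal. C14, α to the oxocarbenium carbon, should equilibrate through the 2,3-dihydrofuran and settle with the hydroazulene syn to the lactone bridge, away from the exo ester on C16. Without water the dioxolane is expected to survive.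

Step 19
Reactants: 25 bicyclic lactone
Product: 26 12-hydroxy lactone (OH on the side of the tetrahydrofuran bridge)
Conditions: KN(SiMe3)2, THF, −78 °C; 2-(phenylsulfonyl)-3-phenyloxaziridine; AcOH quench
Reagents that add atoms: 2-(phenylsulfonyl)-3-phenyloxaziridine, O=S(=O)(N1OC1c1ccccc1)c1ccccc1
Why: Enolate oxidation with an N-sulfonyloxaziridine: the lactone CH2 is more acidic than the α-alkoxy ester C–H, and the oxidant should approach from the side of the tetrahydrofuran bridge because the other face is covered by the hydroazulene on C14.

Step 20
Reactants: 26 12-hydroxy lactone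
Product: 27 12-acetate
Conditions: Ac2O, pyridine, DMAP (cat.), CH2Cl2, 0 °C → rt
Reagents that add atoms: acetic anhydride, CC(=O)OC(C)=O
Why: Acylation of the secondary alcohol with retention at C12.

Step 21
Reactants: 27 12-acetate
Product: 28 C10 ketone
Conditions: pyridinium p-toluenesulfonate, acetone/H2O (10:1), 50 °C
Reagents that add atoms: water, O
Why: Mild acid-catalysed hydrolysis of the dioxolane; the acyloxy acetal was formed under far stronger acid in step 18, and the weak acid limits enolization toward C9.

Step 22
Reactants: 28 C10 ketone
Product: 29 target CNP0215240.1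
Conditions: Zn, CH2Br2, TiCl4 (pre-formed reagent), THF/CH2Cl2, 0 °C → rt
Reagents that add atoms: dibromomethane, BrCBr
Why: Takai–Lombardo methylenation: the zinc–titanium methylene reagent is non-basic and reacts with ketones but not with esters, lactones or acetates, so C9 should not epimerize and the acyl groups stay.

## Compound list

1 | 4,4-dimethylcyclohex-2-en-1-one | CC1(C)CCC(=O)C=C1 | starting material
2 | 4,4-dimethyl-7-(trimethylsilyl)cyclohept-2-en-1-one | CC1(C)CCC([Si](C)(C)C)C(=O)C=C1 | intermediate (not isolated)
3 | 4,4-dimethylcyclohept-2-en-1-one | CC1(C)CCCC(=O)C=C1 | intermediate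
4 | (E)-2-methylbut-2-enal | C/C=C(\C)C=O | starting material
5 | (1E)-2-methyl-1-(triethylsilyloxy)buta-1,3-diene | C=C/C(C)=C/O[Si](CC)(CC)CC | intermediate
6 | (1R,4aR,9aR)-2,5,5-trimethyl-1-(triethylsilyloxy)-1,4,4a,5,6,7,8,9a-octahydro-9H-benzo[7]annulen-9-one (cis-fused; OSiEt3 cis to C10) | CC1=CC[C@H]2C(C)(C)CCCC(=O)[C@H]2[C@H]1O[Si](CC)(CC)CC | intermediate
7 | C10 ethylene ketal of 6 | CC1=CC[C@H]2C(C)(C)CCCC3(OCCO3)[C@H]2[C@H]1O[Si](CC)(CC)CC | intermediate
8 | epoxy silyl ether: 7,8-epoxide of 7 on the face of H5, H9 and H14, OSiEt3 on the opposite face | C[C@@]12O[C@@H]1C[C@H]3C(C)(C)CCCC4(OCCO4)[C@H]3[C@H]2O[Si](CC)(CC)CC | intermediate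
9 | cis-hydroazulene aldehyde: 8-CHO and 7-OSiEt3 on the face of H5/H9, 8-CH3 on the C10 face, C10 dioxolane | O=C[C@]1(C)[C@H](O[Si](CC)(CC)CC)C[C@H]2C(C)(C)CCCC3(OCCO3)[C@@H]12 | intermediate
10 | primary alcohol from 9 (8-CH2OH, 7-OSiEt3) | OC[C@]1(C)[C@H](O[Si](CC)(CC)CC)C[C@H]2C(C)(C)CCCC3(OCCO3)[C@@H]12 | intermediate (not isolated)
11 | diol (8-CH2OH, 7-OH, cis) | OC[C@]1(C)[C@H](O)C[C@H]2C(C)(C)CCCC3(OCCO3)[C@@H]12 | intermediate
12 | cyclic thionocarbonate of 11 | S=C1OC[C@]2(C)[C@H](O1)C[C@H]3C(C)(C)CCCC4(OCCO4)[C@@H]23 | intermediate
13 | O-alkyl S-tributylstannyl thiocarbonate of 14 | CCCC[Sn](CCCC)(CCCC)SC(=O)OC[C@]1(C)CC[C@H]2C(C)(C)CCCC3(OCCO3)[C@@H]12 | intermediate (not isolated)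
14 | 7-deoxy primary alcohol (8-CH2OH) | OC[C@]1(C)CC[C@H]2C(C)(C)CCCC3(OCCO3)[C@@H]12 | intermediate
15 | cis-hydroazulene aldehyde without C7 oxygen | O=C[C@]1(C)CC[C@H]2C(C)(C)CCCC3(OCCO3)[C@@H]12 | intermediate
16 | methyl enol ether (8-CH=CH-OMe, E/Z mixture) | COC=C[C@]1(C)CC[C@H]2C(C)(C)CCCC3(OCCO3)[C@@H]12 | intermediate
17 | (S)-2,2-dimethyl-1,3-dioxolane-4-carbaldehyde | CC1(C)OC[C@H](O1)C=O | starting material
18 | tert-butyl (2E)-3-[(4R)-2,2-dimethyl-1,3-dioxolan-4-yl]prop-2-enoate | CC1(C)OC[C@H](O1)/C=C/C(=O)OC(C)(C)C | intermediate
19 | tert-butyl (2E,4R)-4,5-dihydroxypent-2-enoate | OC[C@H](O)/C=C/C(=O)OC(C)(C)C | intermediate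
20 | (2R,3E)-5-tert-butoxy-2-hydroxy-5-oxopent-3-enoic acid | OC(=O)[C@H](O)/C=C/C(=O)OC(C)(C)C | intermediate
21 | 1-tert-butyl 5-methyl (2E,4R)-4-hydroxypent-2-enedioate | COC(=O)[C@H](O)/C=C/C(=O)OC(C)(C)C | intermediate
22 | mixed bromoacetal (C14–Br; C15 with OMe and the oxygen of 21; C14 and C15 unassigned) | COC(O[C@@H](C(=O)OC)/C=C/C(=O)OC(C)(C)C)C(Br)[C@]1(C)CC[C@H]2C(C)(C)CCCC3(OCCO3)[C@@H]12 | intermediate
23 | 2-methoxytetrahydrofuran (16R-CO2Me, 13-CH2CO2tBu trans to it; C14 and C15 unassigned) | COC1O[C@@H](C(=O)OC)[C@H](CC(=O)OC(C)(C)C)C1[C@]2(C)CC[C@H]3C(C)(C)CCCC4(OCCO4)[C@@H]23 | intermediate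
24 | carboxylic acid from 23 | COC1O[C@@H](C(=O)OC)[C@H](CC(=O)O)C1[C@]2(C)CC[C@H]3C(C)(C)CCCC4(OCCO4)[C@@H]23 | intermediate (not isolated)
25 | bicyclic lactone: 2,7-dioxabicyclo[3.2.1]octan-3-one with C12 as CH2, C10 dioxolane, other centres as in 29 | C12(OCCO1)CCCC(C)(C)[C@@H]3CC[C@@](C)([C@@H]4[C@@H]5OC(=O)C[C@H]4[C@H](C(=O)OC)O5)[C@H]23 | intermediate
26 | 12-hydroxy lactone | C12(OCCO1)CCCC(C)(C)[C@@H]3CC[C@@](C)([C@@H]4[C@@H]5OC(=O)[C@@H](O)[C@H]4[C@H](C(=O)OC)O5)[C@H]23 | intermediate
27 | 12-acetate, C10 dioxolane | C12(OCCO1)CCCC(C)(C)[C@@H]3CC[C@@](C)([C@@H]4[C@@H]5OC(=O)[C@@H](OC(C)=O)[C@H]4[C@H](C(=O)OC)O5)[C@H]23 | intermediate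
28 | C10 ketone | O=C1CCCC(C)(C)[C@@H]2CC[C@@](C)([C@@H]3[C@@H]4OC(=O)[C@@H](OC(C)=O)[C@H]3[C@H](C(=O)OC)O4)[C@H]12 | intermediate
29 | CNP0215240.1 | C=C1CCCC(C)(C)[C@@H]2CC[C@@](C)([C@@H]3[C@@H]4OC(=O)[C@@H](OC(C)=O)[C@H]3[C@H](C(=O)OC)O4)[C@H]12 | target

## Step count and least certain steps

Total: 22 steps. Longest linear sequence: 17 steps (steps 1, 3–11 and 16–22).

**Step 6 (key step).** The most likely failure is attack on the wrong oxygen. The Lewis acid may engage the dioxolane, whose oxygen lies on the lower face behind C8 and can open the activated epoxide or be opened itself. The anti silyloxy oxygen may also take part in a Payne-type isomerization in competition with the C9 shift. Fallback: from 8 the silyl group is removed with Bu4NF to give epoxy alcohol F1, which is heated with Al(OiPr)3 in 2-propanol. The mild aluminium alkoxide binds the free hydroxyl, triggers the same C9 shift and reduces the aldehyde as it forms (tandem semipinacol/Meerwein–Ponndorf–Verley reduction). This delivers diol 11 directly, where the route is rejoined without passing through 9 and step 7.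

**Step 3.** The β-carbon of 3 is neopentyl, so the cycloaddition may be slow enough for acid-induced desilylation of the diene or a stepwise Mukaiyama–Michael pathway to take over, and the higher temperature then needed would erode the enantioselectivity. Fallback: the cycloaddition is run without asymmetric induction (Me2AlCl) and racemic 6 is ketalized as in step 4. Racemic 7 is desilylated (Bu4NF) to allylic alcohol F2, which is esterified with (S)-2-methoxy-2-phenylacetic acid (carbodiimide, DMAP) to the (S)-O-methylmandelate F3. The diastereomers are separated, the correct one is cleaved with K2CO3 in methanol, and resilylation (Et3SiOSO2CF3, 2,6-lutidine) returns 7.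

**Step 17.** The C16 ester is only a modest conformational anchor, so poor facial selectivity in the 5-exo closure would give the C13 epimer, which cannot be corrected later. Fallback: the ester is replaced by a larger group during the cyclization and made afterwards. Diol 19 is silylated at the primary hydroxyl (tBuPh2SiCl, imidazole) to silyl ether alcohol F4. This is joined to 16 with NBS to give bromoacetal F5, which is cyclized with Bu3SnH to tetrahydrofuran F6. Bu4NF frees the primary alcohol F7, TEMPO/NaClO2 oxidation gives the acid F8, and Me3SiCHN2 returns 23.

**Step 18.** The radical closure is expected to leave much of the material with the hydroazulene trans to the C13 arm, and convergence at C14 depends on the oxocarbenium ion losing and regaining H14. If that equilibration is slow, the ion is merely captured reversibly and the wrong C14 configuration persists. Traces of ketone from loss of the dioxolane would simply be re-ketalized as in step 4. Fallback: from 23 methanol is eliminated thermally (pyridinium p-toluenesulfonate, toluene, 110 °C, 5 Å sieves) to the 2,3-dihydrofuran F9. Its C14=C15 bond is then protonated under the conditions of step 18 from the face opposite the C13 arm, which sets C14 kinetically before the lactone closes to 25.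

**Step 19.** Competing deprotonation at C16, or fragmentation of the acyloxy-acetal enolate into a ketene and a lactolate before the oxidant arrives, would consume the lactone. Fallback: 25 is added to LiN(SiMe3)2 in the presence of Me3SiCl at −78 °C so that the enolate is trapped as it forms, giving silyl ketene acetal F10. This is oxidized with dimethyldioxirane (Rubottom oxidation) and desilylated on mildly acidic work-up to give 26.

## Further compounds

F1 | step 6 | epoxy alcohol (8 without the silyl group) | C[C@@]12O[C@@H]1C[C@H]3C(C)(C)CCCC4(OCCO4)[C@H]3[C@H]2O
F2 | step 3 | allylic alcohol (7 without the silyl group) | CC1=CC[C@H]2C(C)(C)CCCC3(OCCO3)[C@H]2[C@H]1O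
F3 | step 3 | (S)-2-methoxy-2-phenylacetate of F2 | CC1=CC[C@H]2C(C)(C)CCCC3(OCCO3)[C@H]2[C@H]1OC(=O)[C@@H](OC)c1ccccc1
F4 | step 17 | tert-butyl (2E,4R)-5-(tert-butyldiphenylsilyloxy)-4-hydroxypent-2-enoate | CC(C)(C)[Si](OC[C@H](O)/C=C/C(=O)OC(C)(C)C)(c1ccccc1)c1ccccc1
F5 | step 17 | mixed bromoacetal from 16 and F4 (C14 and C15 unassigned) | COC(O[C@@H](CO[Si](c4ccccc4)(c5ccccc5)C(C)(C)C)/C=C/C(=O)OC(C)(C)C)C(Br)[C@]1(C)CC[C@H]2C(C)(C)CCCC3(OCCO3)[C@@H]12
F6 | step 17 | 2-methoxytetrahydrofuran with 16-CH2OSi(tBu)Ph2 | COC1O[C@@H](CO[Si](c5ccccc5)(c6ccccc6)C(C)(C)C)[C@H](CC(=O)OC(C)(C)C)C1[C@]2(C)CC[C@H]3C(C)(C)CCCC4(OCCO4)[C@@H]23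
F7 | step 17 | 2-methoxytetrahydrofuran with 16-CH2OH | COC1O[C@@H](CO)[C@H](CC(=O)OC(C)(C)C)C1[C@]2(C)CC[C@H]3C(C)(C)CCCC4(OCCO4)[C@@H]23
F8 | step 17 | 2-methoxytetrahydrofuran 16-carboxylic acid | COC1O[C@@H](C(=O)O)[C@H](CC(=O)OC(C)(C)C)C1[C@]2(C)CC[C@H]3C(C)(C)CCCC4(OCCO4)[C@@H]23
F9 | step 18 | 2,3-dihydrofuran (C14=C15) from 23 | COC(=O)[C@@H]1OC=C([C@H]1CC(=O)OC(C)(C)C)[C@]2(C)CC[C@H]3C(C)(C)CCCC4(OCCO4)[C@@H]23
F10 | step 19 | trimethylsilyl ketene acetal of 25 | C12(OCCO1)CCCC(C)(C)[C@@H]3CC[C@@](C)([C@@H]4[C@@H]5OC(O[Si](C)(C)C)=C[C@H]4[C@H](C(=O)OC)O5)[C@H]23
A1 | alternative 1 | ethyl 2-diazo-2-{5-[2-(tert-butyldimethylsilyloxy)ethyl]-5-methylcyclopent-1-en-1-yl}acetate | CCOC(=O)C(=[N+]=[N-])C1=CCC[C@@]1(C)CCO[Si](C)(C)C(C)(C)C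
A2 | alternative 1 | 4-methylpenta-1,3-diene | C=CC=C(C)C
A3 | alternative 1 | bicyclo[5.3.0]decadiene ester with C5 set | CCOC(=O)C1=C2[C@](C)(CCO[Si](C)(C)C(C)(C)C)CC[C@H]2C(C)(C)C=CC1
A4 | alternative 2 | β-alkoxyacrylate 1,5-diene on the hydroazulene | C=C1CCCC(C)(C)[C@@H]2CC[C@@](C)(/C=C/[C@@H](O/C=C/C(=O)OC(C)(C)C)C(=O)OC)[C@H]12
A5 | alternative 2 | 2-oxabicyclo[2.1.1]hexane diester (C12 unassigned) | C=C1CCCC(C)(C)[C@@H]2CC[C@@](C)([C@@H]3[C@H]4O[C@@H](C(=O)OC)[C@@H]3C4C(=O)OC(C)(C)C)[C@H]12
A6 | alternative 3 | trans-decalin with equatorial C9 mesylate and 2-pivaloyloxyethyl arm on C8 | CC1(C)CCC[C@@]2(C)[C@H]1CC[C@@](C)(CCOC(=O)C(C)(C)C)[C@@H]2OS(C)(=O)=O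
A7 | alternative 3 | cis-hydroazulene with exocyclic methylene and 2-pivaloyloxyethyl arm on C8 | C=C1CCCC(C)(C)[C@@H]2CC[C@@](C)(CCOC(=O)C(C)(C)C)[C@H]12
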